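## Retrosynthetic overview

1. Last C=C bond: C11=C12 by Wittig reaction of the C15 hydroxy phosphonium salt (β end) with a C25 butenolide trienal.
2. Butenolide: the lactone O–C11' bond is closed by 5-exo-dig attack of a carboxylate on a (Z)-2-en-4-ynoic acid, which fixes the 11'Z ylidene. That acid is made in the same flask by carboxylate-directed C–H alkynylation (C10'–C11') of an α-substituted acrylic acid with a C11 bromoalkyne aldehyde cut from the C10 dialdehyde.
3. ε-End acrylic acid from (R)-α-ionone: C6' from the chiral pool, C3' by allylic oxidation and catalyst-controlled reduction, the carboxyl carbon by carbonylation of the methyl-ketone enol triflate.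
4. β-End C15 salt from (4R,6R)-actinol: enol triflate, Sonogashira coupling with the C6 enynol, trans reduction, phosphonium salt.
5. Ring order: both six-membered rings are bought in intact; the butenolide is the only ring made (step 11), before the last C=C bond.

Assumption: carotenoid numbering is used for the target (3R,3'R,6'R; 11'Z exocyclic, all other chain double bonds E), and (R)-α-ionone of at least 98% ee (fermentation flavour grade), (4R,6R)-actinol, (E)-3-methylpent-2-en-4-yn-1-ol and the C10 dialdehyde are taken as purchasable.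

## Route

Step 1
Reactants: 1 (4R,6R)-4-hydroxy-2,2,6-trimethylcyclohexan-1-one
Product: 3 (4R)-4-hydroxy-2,6,6-trimethylcyclohex-1-en-1-yl trifluoromethanesulfonate, via dilithium alkoxide enolate 2 (not isolated)
Conditions: LiN(iPr)2 (2.2 equiv), THF, -78 to 0 °C; PhNTf2 (1.05 equiv), -78 °C to rt; aq NH4Cl
Reagents that add atoms: N-phenylbis(trifluoromethanesulfonimide), O=S(=O)(N(c1ccccc1)S(=O)(=O)C(F)(F)F)C(F)(F)F
Why: The ketone can enolise only towards C6, so once the hydroxyl sits as its lithium alkoxide the single tetrasubstituted lithium enolate is O-sulfonylated by PhNTf2 (enolate triflation, the aliphatic alkoxide reacting far more slowly), which erases the unwanted C6 centre and leaves the C4 (R) carbinol, the future C3 of the β end, untouched.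

Step 2
Reactants: 3 (4R)-4-hydroxy-2,6,6-trimethylcyclohex-1-en-1-yl trifluoromethanesulfonate, 4 (2E)-3-methylpent-2-en-4-yn-1-ol
Product: 5 (2E)-5-[(4R)-4-hydroxy-2,6,6-trimethylcyclohex-1-en-1-yl]-3-methylpent-2-en-4-yn-1-ol
Conditions: PdCl2(PPh3)2 (3 mol %), CuI (6 mol %), Et3N, DMF, 50 °C
Reagents that add atoms: none
Why: Sonogashira coupling of the hindered cyclohexenyl triflate with the terminal alkyne of the unprotected enynol forms the C6–C7 bond, the 9E geometry is carried in by 4 and no stereocentre is touched.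

Step 3
Reactants: 5 (2E)-5-[(4R)-4-hydroxy-2,6,6-trimethylcyclohex-1-en-1-yl]-3-methylpent-2-en-4-yn-1-ol
Product: 6 (2E,4E)-5-[(4R)-4-hydroxy-2,6,6-trimethylcyclohex-1-en-1-yl]-3-methylpenta-2,4-dien-1-ol
Conditions: NaAlH2(OCH2CH2OMe)2 (3.5 equiv), THF, 0 °C to rt; aq potassium sodium tartrate
Reagents that add atoms: none
Why: Alkoxide-directed trans-hydroalumination of the conjugated 2-en-4-yn-1-ol and protonolysis reduce only the triple bond and give the 7E alkene (hydroxyl-directed aluminium hydride reduction of an enynol to the E,E-dienol).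

Step 4
Reactants: 6 (2E,4E)-5-[(4R)-4-hydroxy-2,6,6-trimethylcyclohex-1-en-1-yl]-3-methylpenta-2,4-dien-1-ol
Product: 7 [(2E,4E)-5-[(4R)-4-hydroxy-2,6,6-trimethylcyclohex-1-en-1-yl]-3-methylpenta-2,4-dien-1-yl]triphenylphosphonium bromide
Conditions: PPh3·HBr (1.05 equiv), MeOH, rt, dark
Reagents that add atoms: triphenylphosphine hydrobromide, [PH+](c1ccccc1)(c1ccccc1)c1ccccc1.[Br-]
Why: The primary dienylic alcohol ionises under HBr to a pentadienyl cation that PPh3 captures at the terminal carbon (phosphonium salt formation of SN1 type), while the secondary ring alcohol does not ionise, so the C3 centre is kept.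

Step 5
Reactants: 8 (3E)-4-[(1R)-2,6,6-trimethylcyclohex-2-en-1-yl]but-3-en-2-one ((R)-α-ionone)
Product: 9 4-[(1R)-2,6,6-trimethylcyclohex-2-en-1-yl]butan-2-one
Conditions: Cu(OAc)2·H2O (3 mol %), 1,2-bis(diphenylphosphino)benzene (3 mol %), PhMe2SiH (1.5 equiv), tBuOH (1.5 equiv), toluene, rt
Reagents that add atoms: none
Why: Ligated copper hydride conjugate reduction delivers hydride to the enone only and leaves the isolated trisubstituted ring alkene alone, and the neutral conditions avoid the acid- or base-induced migration of that alkene that would erase the C6' centre.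

Step 6
Reactants: 9 4-[(1R)-2,6,6-trimethylcyclohex-2-en-1-yl]butan-2-one
Product: 11 4-[(1R)-2,6,6-trimethylcyclohex-2-en-1-yl]but-1-en-2-yl trifluoromethanesulfonate, via potassium enolate 10 (not isolated)
Conditions: KN(SiMe3)2 (1.1 equiv), THF, -78 °C; PhNTf2 (1.1 equiv), -78 to 0 °C; aq NH4Cl
Reagents that add atoms: N-phenylbis(trifluoromethanesulfonimide), O=S(=O)(N(c1ccccc1)S(=O)(=O)C(F)(F)F)C(F)(F)F
Why: Kinetic deprotonation of the methyl ketone by the bulky amide at -78 °C takes a methyl proton and O-triflation of the terminal enolate gives the 2-triflyloxy-1-alkene (regioselective enol triflate formation), the remote stereocentre being unaffected.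

Step 7
Reactants: 11 4-[(1R)-2,6,6-trimethylcyclohex-2-en-1-yl]but-1-en-2-yl trifluoromethanesulfonate
Product: 12 4-[(1R)-2,6,6-trimethyl-4-oxocyclohex-2-en-1-yl]but-1-en-2-yl trifluoromethanesulfonate
Conditions: Rh2(caprolactamate)4 (1 mol %), tBuOOH (70% aq, 5 equiv), K2CO3 (0.5 equiv), CH2Cl2, rt
Reagents that add atoms: tert-butyl hydroperoxide, CC(C)(C)OO
Why: Dirhodium-catalysed allylic oxidation with tBuOOH (peroxyl-radical hydrogen abstraction, then oxidation) attacks the only allylic ring methylene to give the conjugated enone, the tertiary allylic hydrogen at the stereocentre being shielded by the gem-dimethyl group and side chain and the electron-poor enol triflate being inert.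

Step 8
Reactants: 12 4-[(1R)-2,6,6-trimethyl-4-oxocyclohex-2-en-1-yl]but-1-en-2-yl trifluoromethanesulfonate
Product: 13 4-[(1R,4R)-4-hydroxy-2,6,6-trimethylcyclohex-2-en-1-yl]but-1-en-2-yl trifluoromethanesulfonate
Conditions: (S)-2-methyl-CBS-oxazaborolidine (20 mol %), catecholborane (1.5 equiv), toluene, -78 °C
Reagents that add atoms: none
Why: Corey–Bakshi–Shibata reduction, in which the (S)-oxazaborolidine binds the carbonyl with the alkenyl branch as the large group and delivers hydride 1,2 to give the 4R carbinol (the 3'R centre, trans to the C6' side chain) under catalyst control, the existing centre being 1,4-remote.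

Step 9
Reactants: 13 4-[(1R,4R)-4-hydroxy-2,6,6-trimethylcyclohex-2-en-1-yl]but-1-en-2-yl trifluoromethanesulfonate
Product: 14 2-{2-[(1R,4R)-4-hydroxy-2,6,6-trimethylcyclohex-2-en-1-yl]ethyl}prop-2-enoic acid
Conditions: Pd(OAc)2 (5 mol %), PPh3 (10 mol %), CO (1 atm), KOAc (4 equiv), H2O (10 equiv), DMF, 50 °C; work-up at pH 3
Reagents that add atoms: carbon monoxide, [C-]#[O+]; water, O
Why: Palladium-catalysed hydroxycarbonylation of the vinyl triflate (oxidative addition, CO insertion, capture of the acyl palladium by acetate and water) gives the α-substituted acrylic acid directly, the free allylic alcohol being tolerated and no stereocentre involved.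

Step 10
Reactants: 15 (2E,4E,6E)-2,7-dimethylocta-2,4,6-trienedial
Product: 17 (2E,4E,6E)-9-bromo-2,7-dimethylnona-2,4,6-trien-8-ynal, via gem-dibromoalkene 16 (not isolated)
Conditions: [Ph3PCHBr2]Br (1.0 equiv), KOtBu (1.0 equiv), THF, 0 °C, then 15 (3 equiv), rt; DBU (2.5 equiv), MeCN, rt, dark
Reagents that add atoms: (dibromomethyl)triphenylphosphonium bromide, BrC(Br)[P+](c1ccccc1)(c1ccccc1)c1ccccc1.[Br-]
Why: Wittig-type dibromo-olefination (first stage of the Ramirez/Corey–Fuchs sequence) of one aldehyde of the symmetric dialdehyde, kept in excess to suppress double reaction, then DBU-induced anti elimination of HBr from the conjugated gem-dibromoalkene gives the 1-bromoalkyne with the three E double bonds unchanged.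

Step 11
Reactants: 14 2-{2-[(1R,4R)-4-hydroxy-2,6,6-trimethylcyclohex-2-en-1-yl]ethyl}prop-2-enoic acid, 17 (2E,4E,6E)-9-bromo-2,7-dimethylnona-2,4,6-trien-8-ynal
Product: 19 (2E,4E,6E,8Z)-8-(4-{2-[(1R,4R)-4-hydroxy-2,6,6-trimethylcyclohex-2-en-1-yl]ethyl}-5-oxofuran-2(5H)-ylidene)-2,7-dimethylocta-2,4,6-trienal, via (2Z)-enynoic acid 18 (not isolated)
Conditions: [Rh(C5Me5)(MeCN)3](SbF6)2 (5 mol %), K2CO3 (1.2 equiv), tert-amyl alcohol/THF, 40 °C, dark; then Ag2CO3 (10 mol %), rt
Reagents that add atoms: none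
Why: Proposed new method: a redox-neutral carboxylate-directed vinylic C–H alkynylation joined to a 5-exo-dig lactonisation, in which the carboxylate of 14 binds trivalent rhodium, concerted metalation–deprotonation removes the β-hydrogen cis to it (five-membered rhodacycle), bromoalkyne 17 inserts with the new C–C bond at its bromine-bearing carbon (rhodium on the carbon carrying the conjugating trienyl group), β-bromide elimination releases the (2Z)-enynoic acid 18 with rhodium still trivalent, and the carboxylate oxygen then adds anti to the alkyne activated by monovalent silver so that protodemetalation forms the lactone C–O bond and the Z exocyclic alkene; the closest known reactions are the carboxylate-directed ortho C–H alkynylation of benzoic acids with silyl bromoalkynes under half-sandwich late-metal catalysis, the rhodium-catalysed coupling of acrylic acids with alkynes to 2-pyranones, and the palladium/copper coupling–lactonisation of (Z)-3-iodoacrylic acids with terminal alkynes, none of which has been shown for an α-alkylacrylic acid with a polyenyl bromoalkyne.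

Step 12
Reactants: 7 [(2E,4E)-5-[(4R)-4-hydroxy-2,6,6-trimethylcyclohex-1-en-1-yl]-3-methylpenta-2,4-dien-1-yl]triphenylphosphonium bromide, 19 (2E,4E,6E,8Z)-8-(4-{2-[(1R,4R)-4-hydroxy-2,6,6-trimethylcyclohex-2-en-1-yl]ethyl}-5-oxofuran-2(5H)-ylidene)-2,7-dimethylocta-2,4,6-trienal
Product: 21 (3R,3'R,6'R,11'Z)-3,3'-dihydroxy-7',8'-dihydro-β,ε-caroten-19',11'-olide, via phosphorus ylide 20 (not isolated)
Conditions: 1,2-epoxybutane (10 equiv), EtOH/CH2Cl2, 60 °C, dark, argon; then EtOAc/heptane, 80 °C (11Z to 11E)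
Reagents that add atoms: none
Why: Wittig olefination under base-free epoxide conditions (bromide opens the epoxide and the alkoxide so formed generates the ylide, so the enol lactone never meets a stoichiometric strong base) forms C11=C12, and the usual thermal equilibration converts the 11Z portion to the all-E chain while the thermodynamically preferred 11'Z ylidene and all three stereocentres stay untouched.

## Compound list

1 | (4R,6R)-4-hydroxy-2,2,6-trimethylcyclohexan-1-one (actinol) | CC1(C)C[C@H](O)C[C@@H](C)C1=O | starting material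
2 | dilithium (4R)-2,6,6-trimethylcyclohex-1-ene-1,4-bis(olate) | [Li+].[Li+].CC1=C([O-])C(C)(C)C[C@H]([O-])C1 | intermediate
3 | (4R)-4-hydroxy-2,6,6-trimethylcyclohex-1-en-1-yl trifluoromethanesulfonate | CC1=C(OS(=O)(=O)C(F)(F)F)C(C)(C)C[C@H](O)C1 | intermediate
4 | (2E)-3-methylpent-2-en-4-yn-1-ol | C#C/C(C)=C/CO | starting material
5 | (2E)-5-[(4R)-4-hydroxy-2,6,6-trimethylcyclohex-1-en-1-yl]-3-methylpent-2-en-4-yn-1-ol | CC1=C(C#C/C(C)=C/CO)C(C)(C)C[C@H](O)C1 | intermediate
6 | (2E,4E)-5-[(4R)-4-hydroxy-2,6,6-trimethylcyclohex-1-en-1-yl]-3-methylpenta-2,4-dien-1-ol | CC1=C(/C=C/C(C)=C/CO)C(C)(C)C[C@H](O)C1 | intermediate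
7 | [(2E,4E)-5-[(4R)-4-hydroxy-2,6,6-trimethylcyclohex-1-en-1-yl]-3-methylpenta-2,4-dien-1-yl]triphenylphosphonium bromide | CC1=C(/C=C/C(C)=C/C[P+](c2ccccc2)(c2ccccc2)c2ccccc2)C(C)(C)C[C@H](O)C1.[Br-] | intermediate
8 | (3E)-4-[(1R)-2,6,6-trimethylcyclohex-2-en-1-yl]but-3-en-2-one ((R)-α-ionone) | CC1=CCCC(C)(C)[C@H]1/C=C/C(C)=O | starting material
9 | 4-[(1R)-2,6,6-trimethylcyclohex-2-en-1-yl]butan-2-one | CC1=CCCC(C)(C)[C@H]1CCC(C)=O | intermediate
10 | potassium 4-[(1R)-2,6,6-trimethylcyclohex-2-en-1-yl]but-1-en-2-olate | CC1=CCCC(C)(C)[C@H]1CCC(=C)[O-].[K+] | intermediate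
11 | 4-[(1R)-2,6,6-trimethylcyclohex-2-en-1-yl]but-1-en-2-yl trifluoromethanesulfonate | CC1=CCCC(C)(C)[C@H]1CCC(=C)OS(=O)(=O)C(F)(F)F | intermediate
12 | 4-[(1R)-2,6,6-trimethyl-4-oxocyclohex-2-en-1-yl]but-1-en-2-yl trifluoromethanesulfonate | CC1=CC(=O)CC(C)(C)[C@H]1CCC(=C)OS(=O)(=O)C(F)(F)F | intermediate
13 | 4-[(1R,4R)-4-hydroxy-2,6,6-trimethylcyclohex-2-en-1-yl]but-1-en-2-yl trifluoromethanesulfonate | CC1=C[C@H](O)CC(C)(C)[C@H]1CCC(=C)OS(=O)(=O)C(F)(F)F | intermediate
14 | 2-{2-[(1R,4R)-4-hydroxy-2,6,6-trimethylcyclohex-2-en-1-yl]ethyl}prop-2-enoic acid | CC1=C[C@H](O)CC(C)(C)[C@H]1CCC(=C)C(=O)O | intermediate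
15 | (2E,4E,6E)-2,7-dimethylocta-2,4,6-trienedial | O=C/C(C)=C/C=C/C=C(C)/C=O | starting material
16 | (2E,4E,6E)-9,9-dibromo-2,7-dimethylnona-2,4,6,8-tetraenal | O=C/C(C)=C/C=C/C=C(C)/C=C(Br)Br | intermediate
17 | (2E,4E,6E)-9-bromo-2,7-dimethylnona-2,4,6-trien-8-ynal | O=C/C(C)=C/C=C/C=C(C)/C#CBr | intermediate
18 | (2Z,6E,8E,10E)-2-{2-[(1R,4R)-4-hydroxy-2,6,6-trimethylcyclohex-2-en-1-yl]ethyl}-6,11-dimethyl-12-oxododeca-2,6,8,10-tetraen-4-ynoic acid | CC1=C[C@H](O)CC(C)(C)[C@H]1CC/C(C(=O)O)=C/C#C/C(C)=C/C=C/C=C(C)/C=O | intermediate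
19 | (2E,4E,6E,8Z)-8-(4-{2-[(1R,4R)-4-hydroxy-2,6,6-trimethylcyclohex-2-en-1-yl]ethyl}-5-oxofuran-2(5H)-ylidene)-2,7-dimethylocta-2,4,6-trienal | CC1=C[C@H](O)CC(C)(C)[C@H]1CCC1=C/C(=C/C(C)=C/C=C/C=C(C)/C=O)OC1=O | intermediate
20 | [(2E,4E)-5-[(4R)-4-hydroxy-2,6,6-trimethylcyclohex-1-en-1-yl]-3-methylpenta-2,4-dien-1-ylidene]triphenylphosphorane | CC1=C(/C=C/C(C)=C/C=P(c2ccccc2)(c2ccccc2)c2ccccc2)C(C)(C)C[C@H](O)C1 | intermediate
21 | (3R,3'R,6'R,11'Z)-3,3'-dihydroxy-7',8'-dihydro-β,ε-caroten-19',11'-olide (CNP0242041.1) | CC1=C[C@H](O)CC(C)(C)[C@H]1CCC1=C/C(=C/C(C)=C/C=C/C=C(C)/C=C/C=C(C)/C=C/C2=C(C)C[C@@H](O)CC2(C)C)OC1=O | target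

## Step count and risks

Total step count: 12. Longest linear sequence: 7 steps (8 to 21 through steps 5, 6, 7, 8, 9, 11 and 12).

The three steps most likely to fail:

1. Step 11, the proposed cascade. Metalation may be slow at 40 °C, the carboxylate may add across the bromoalkyne instead, or closure may go 6-endo to the pyranone. The fallback uses known chemistry, sets out from 14 and 15, and comes back at 19. Alkylation of 14 with allyl bromide (K2CO3, DMF) gives the allyl ester F1. Ring-closing metathesis with the second-generation Grubbs catalyst (toluene, 80 °C) gives the 3-substituted furan-2(5H)-one F2. TBSOTf (3.3 equiv) and iPr2NEt in CH2Cl2 convert F2 in the flask into the bis-silylated 2-silyloxyfuran F3, which adds in a vinylogous Mukaiyama aldol reaction to an excess of 15 to give the silylated aldol adduct F4. DBU then eliminates silanol to give the silyl-protected Z-ylidenebutenolide F5, and HF·pyridine in THF removes the ring silyl ether and returns 19. This fallback builds the ylidene by C=C formation instead of lactone closure.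

2. Step 8, the catalyst-controlled reduction. The chiral catalyst may not override the substrate bias, or may give a poor diastereomer ratio. The fallback sets out from 12 and comes back at 13. Luche reduction (NaBH4, CeCl3·7H2O, MeOH, -78 °C) without chiral control gives 13 together with its C4 epimer, the cis alcohol F6, and the two are separated by chromatography. F6 is inverted by Mitsunobu esterification (4-nitrobenzoic acid, PPh3, DIAD, THF, 0 °C) to the trans 4-nitrobenzoate F7, and methanolysis (K2CO3, MeOH, 0 °C) returns 13.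

3. Step 12, the final Wittig reaction. The enol lactone of 19 may open, or the chain may give an inseparable isomer mixture. The fallback changes the order of assembly, sets out from 7, 15 and 14, and comes back at 21. Wittig reaction of 7 with an excess of 15 (NaOMe, CH2Cl2/MeOH, then thermal isomerisation) gives the C25 hydroxy aldehyde F8. The one-flask dibromo-olefination and elimination of step 10 converts F8 through the gem-dibromoalkene F9 into the C26 bromoalkyne F10. The conditions of step 11 then join F10 to 14 and close the butenolide last, through the enynoic acid F11, to give 21 directly. This fallback still depends on the new cascade.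

Further compounds

F1 | step 11 | prop-2-en-1-yl 2-{2-[(1R,4R)-4-hydroxy-2,6,6-trimethylcyclohex-2-en-1-yl]ethyl}prop-2-enoate | CC1=C[C@H](O)CC(C)(C)[C@H]1CCC(=C)C(=O)OCC=C
F2 | step 11 | 3-{2-[(1R,4R)-4-hydroxy-2,6,6-trimethylcyclohex-2-en-1-yl]ethyl}furan-2(5H)-one | CC1=C[C@H](O)CC(C)(C)[C@H]1CCC1=CCOC1=O
F3 | step 11 | tert-butyl{[3-(2-{(1R,4R)-4-[(tert-butyldimethylsilyl)oxy]-2,6,6-trimethylcyclohex-2-en-1-yl}ethyl)furan-2-yl]oxy}dimethylsilane | CC1=C[C@H](O[Si](C)(C)C(C)(C)C)CC(C)(C)[C@H]1CCc1ccoc1O[Si](C)(C)C(C)(C)C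
F4 | step 11 | (2E,4E,6E)-8-[(tert-butyldimethylsilyl)oxy]-8-[4-(2-{(1R,4R)-4-[(tert-butyldimethylsilyl)oxy]-2,6,6-trimethylcyclohex-2-en-1-yl}ethyl)-5-oxo-2,5-dihydrofuran-2-yl]-2,7-dimethylocta-2,4,6-trienal (diastereomer mixture at the two new centres) | CC1=C[C@H](O[Si](C)(C)C(C)(C)C)CC(C)(C)[C@H]1CCC1=CC(OC1=O)C(O[Si](C)(C)C(C)(C)C)/C(C)=C/C=C/C=C(C)/C=O
F5 | step 11 | (2E,4E,6E,8Z)-8-[4-(2-{(1R,4R)-4-[(tert-butyldimethylsilyl)oxy]-2,6,6-trimethylcyclohex-2-en-1-yl}ethyl)-5-oxofuran-2(5H)-ylidene]-2,7-dimethylocta-2,4,6-trienal | CC1=C[C@H](O[Si](C)(C)C(C)(C)C)CC(C)(C)[C@H]1CCC1=C/C(=C/C(C)=C/C=C/C=C(C)/C=O)OC1=O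
F6 | step 8 | 4-[(1R,4S)-4-hydroxy-2,6,6-trimethylcyclohex-2-en-1-yl]but-1-en-2-yl trifluoromethanesulfonate | CC1=C[C@@H](O)CC(C)(C)[C@H]1CCC(=C)OS(=O)(=O)C(F)(F)F
F7 | step 8 | (1R,4R)-3,5,5-trimethyl-4-{3-[(trifluoromethanesulfonyl)oxy]but-3-en-1-yl}cyclohex-2-en-1-yl 4-nitrobenzoate | CC1=C[C@H](OC(=O)c2ccc(cc2)[N+](=O)[O-])CC(C)(C)[C@H]1CCC(=C)OS(=O)(=O)C(F)(F)F
F8 | step 12 | (2E,4E,6E,8E,10E,12E)-13-[(4R)-4-hydroxy-2,6,6-trimethylcyclohex-1-en-1-yl]-2,7,11-trimethyltrideca-2,4,6,8,10,12-hexaenal | CC1=C(/C=C/C(C)=C/C=C/C(C)=C/C=C/C=C(C)/C=O)C(C)(C)C[C@H](O)C1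
F9 | step 12 | (1R)-4-[(1E,3E,5E,7E,9E,11E)-14,14-dibromo-3,7,12-trimethyltetradeca-1,3,5,7,9,11,13-heptaen-1-yl]-3,5,5-trimethylcyclohex-3-en-1-ol | CC1=C(/C=C/C(C)=C/C=C/C(C)=C/C=C/C=C(C)/C=C(Br)Br)C(C)(C)C[C@H](O)C1
F10 | step 12 | (1R)-4-[(1E,3E,5E,7E,9E,11E)-14-bromo-3,7,12-trimethyltetradeca-1,3,5,7,9,11-hexaen-13-yn-1-yl]-3,5,5-trimethylcyclohex-3-en-1-ol | CC1=C(/C=C/C(C)=C/C=C/C(C)=C/C=C/C=C(C)/C#CBr)C(C)(C)C[C@H](O)C1
F11 | step 12 | (2Z,6E,8E,10E,12E,14E,16E)-17-[(4R)-4-hydroxy-2,6,6-trimethylcyclohex-1-en-1-yl]-2-{2-[(1R,4R)-4-hydroxy-2,6,6-trimethylcyclohex-2-en-1-yl]ethyl}-6,11,15-trimethylheptadeca-2,6,8,10,12,14,16-heptaen-4-ynoic acid | CC1=C[C@H](O)CC(C)(C)[C@H]1CC/C(C(=O)O)=C/C#C/C(C)=C/C=C/C=C(C)/C=C/C=C(C)/C=C/C1=C(C)C[C@@H](O)CC1(C)C
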